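## Retrosynthetic overview
1. The target comes from its 2,5-dibenzoate isomer by an O2→O7 benzoyl shift, which is possible because C7 and O2 are cis on the ring.
2. The 2,5-dibenzoate comes from a trans-bis-epoxy alcohol and 2 PhCO2H, by two SN2 openings at the outer carbons C2 and C5.
3. The trans-bis-epoxy alcohol comes from (cyclohexa-1,5-dien-1-yl)methanol. Both oxiranes (rings B and C) are made in one flask: Ti/L-(+)-tartrate for C1=C2, then OH-directed vanadium for C5=C6. This key step sets all four stereocentres.
4. The dienol (ring A) comes from a propargyl silyl ether and 1,5-cyclooctadiene by tandem enyne cross-metathesis/ring closure.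
5. Ring order: A first, then B and C together. B and C are opened again in the following step.

Assumption: the target is taken as (1S,2R,5R,6S). Target locants are used for every compound: C1 = quaternary carbon, C2 = CH(OH) next to CH2, C3/C4 = CH2, C5 = CH(OBz), C6 = CH(OH), C7 = exocyclic CH2. β is the face towards the viewer when C1→C6 runs clockwise. The target is 1β-OH, 7α, 2α-OH, 5β-OBz, 6α-OH.

## Route

**Step 1**
Reactants: 1 trimethyl(prop-2-yn-1-yloxy)silane; 2 (1Z,5Z)-cycloocta-1,5-diene
Product: 4 (cyclohexa-1,5-dien-1-yl)methanol, via dienyl trimethylsilyl ether 3 (not isolated)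
Conditions: RuCl2(=CHPh)(PCy3)(H2IMes) (second-generation Grubbs catalyst, 5 mol %), 2 (1.5 equiv), CH2Cl2, 40 °C, slow addition of 1; then K2CO3 (cat.), MeOH, 23 °C
Reagents that add atoms: none
Why: This is a tandem enyne cross-metathesis/ring-closing metathesis under methylene-free conditions, in which the Ru alkylidene opened from 2 adds to the terminal alkyne of 1 and the resulting vinyl carbene closes onto the internal alkene four carbons away to give the 2-substituted cyclohexa-1,3-diene (ring A), after which mild methanolysis removes the labile Me3Si group; no stereocentre is formed.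

**Step 2 (key step)**
Reactants: 4 (cyclohexa-1,5-dien-1-yl)methanol
Product: 6 [(1S,2S,5S,6S)-1,2:5,6-diepoxycyclohexyl]methanol (trans-bis-epoxide), via vinyl oxirane 5 (not isolated)
Conditions: Ti(OiPr)4 (10 mol %), L-(+)-diisopropyl tartrate (12 mol %), t-BuOOH (3 equiv, decane), 4 Å molecular sieves, CH2Cl2, −20 °C; then VO(acac)2 (3 mol %), −20 → 10 °C, same flask
Reagents that add atoms: tert-butyl hydroperoxide, CC(C)(C)OO
Why: Proposed new method: a Katsuki–Sharpless asymmetric epoxidation is relayed in the same flask into a VO(acac)2/t-BuOOH hydroxyl-directed epoxidation; the Ti–L-(+)-tartrate complex oxidises only the allylic trisubstituted C1=C2 bond and, as with other 2,3-disubstituted allylic alcohols, gives the (2S)-type epoxy alcohol 5 (C1 S, C2 S, oxirane O β), which puts C7 on the α face, so the homoallylic vanadate ester formed after VO(acac)2 is added can deliver oxygen to C5=C6 only from that α face (also the face vinyl oxiranes prefer on dipole grounds), setting C5 (S) and C6 (S) and giving the trans-bis-epoxide; the closest known reaction types are the Sharpless epoxidation of dienols and the VO(acac)2-catalysed syn-epoxidation of cyclic homoallylic alcohols.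

**Step 3**
Reactants: 6 [(1S,2S,5S,6S)-1,2:5,6-diepoxycyclohexyl]methanol
Product: 7 (1R,2R,5R,6S)-1,6-dihydroxy-1-(hydroxymethyl)cyclohexane-2,5-diyl dibenzoate
Conditions: PhCO2H (3 equiv), Ti(OiPr)4 (1.5 equiv), CH2Cl2, 23 °C; aqueous work-up
Reagents that add atoms: benzoic acid, O=C(O)c1ccccc1
Why: This is a Ti(OiPr)4-mediated opening of epoxy alcohols by a carboxylic acid (Caron–Sharpless type), in which titanium bound at O7/O1 activates both oxiranes and benzoate attacks by SN2 the carbon remote from the oxygenated quaternary centre in each ring (C2 = C-3 of the 2,3-epoxy alcohol, C5 = distal carbon of the second oxirane, matching the outer-carbon opening of trans-cyclohexadiene diepoxide), so C2 and C5 are inverted to R (2α-OBz, 5β-OBz) while the C1–O and C6–O bonds keep their configuration.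

**Step 4**
Reactants: 7 (1R,2R,5R,6S)-1,6-dihydroxy-1-(hydroxymethyl)cyclohexane-2,5-diyl dibenzoate
Product: 8 [(1S,2R,5R,6S)-5-(benzoyloxy)-1,2,6-trihydroxycyclohexyl]methyl benzoate
Conditions: DBU (0.2 equiv), MeCN, 23 °C
Reagents that add atoms: none
Why: This is a base-catalysed intramolecular 1,3-O→O acyl migration through a six-membered orthoacid intermediate (the analogue of the O-4→O-6 benzoyl shift in pyranosides), which works because O2 and C7 are cis, the primary benzoate is the thermodynamic product, the O5 benzoate stays because its only neighbour O6 is trans and more hindered, and no C–O bond at a stereocentre is broken (the C1 descriptor changes from R to S only through CIP ranking).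

## Compound list
1 | trimethyl(prop-2-yn-1-yloxy)silane | C#CCO[Si](C)(C)C | starting material
2 | (1Z,5Z)-cycloocta-1,5-diene | C1C/C=C\CC/C=C\1 | starting material
3 | (cyclohexa-1,5-dien-1-ylmethoxy)trimethylsilane | C[Si](C)(C)OCC1=CCCC=C1 | intermediate
4 | (cyclohexa-1,5-dien-1-yl)methanol | OCC1=CCCC=C1 | intermediate
5 | [(1S,6S)-7-oxabicyclo[4.1.0]hept-2-en-1-yl]methanol (C1–C2 β-oxirane, C7 α, C5=C6 intact) | OC[C@]12O[C@H]1CCC=C2 | intermediate
6 | [(1S,2S,5S,6S)-1,2:5,6-diepoxycyclohexyl]methanol (C1–C2 oxirane O β, C5–C6 oxirane O α, CH2OH α) | OC[C@]12O[C@H]1CC[C@@H]3O[C@H]23 | intermediate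
7 | (1R,2R,5R,6S)-1,6-dihydroxy-1-(hydroxymethyl)cyclohexane-2,5-diyl dibenzoate (1β-OH, 7α-CH2OH, 2α-OBz, 5β-OBz, 6α-OH) | OC[C@]1(O)[C@H](OC(=O)c2ccccc2)CC[C@@H](OC(=O)c2ccccc2)[C@@H]1O | intermediate
8 | [(1S,2R,5R,6S)-5-(benzoyloxy)-1,2,6-trihydroxycyclohexyl]methyl benzoate | O=C(OC[C@]1(O)[C@H](O)CC[C@@H](OC(=O)c2ccccc2)[C@@H]1O)c1ccccc1 | target

Total step count: 4. Longest linear sequence: 4.

## Steps most likely to fail

**Step 2.** Vinyl oxirane 5 has a tertiary allylic C–O bond that the Ti or V Lewis acids may open, and the second oxidation may stall. The fallback runs from 4 back to 6 and replaces catalytic enantiocontrol with a resolution. VO(acac)2 (2 mol %) with t-BuOOH (2.5 equiv) in CH2Cl2 at 0 °C epoxidises 4 twice under hydroxyl direction to the racemic trans-bis-epoxy alcohol F1. DCC/DMAP esterification with (S)-2-methoxy-2-phenylacetic acid gives the (S)-O-methylmandelate of the (1S,2S,5S,6S)-alcohol F2 together with the (S)-O-methylmandelate of the (1R,2R,5R,6R)-alcohol F3. The two diastereomers are separated on silica gel, and K2CO3/MeOH on F2 releases 6.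

**Step 3.** The non-chelated C5–C6 oxirane may be inert to the titanium conditions. Alternatively, the C1 alkoxide freed by the first opening may attack C6 (epoxide migration). The fallback runs from 6 back to 8 and bypasses 7, opening the two oxiranes one at a time by different activation modes.
- PhCO2H (1.0 equiv) and Ti(OiPr)4 (1.2 equiv) at 0 °C react only with the chelating 2,3-epoxy alcohol unit and give the 2-O-benzoyl 5,6-epoxy 1,7-diol F4.
- Catalytic DBU moves the benzoyl group to O7 to give the 7-O-benzoyl 5,6-epoxy 1,2-diol F5.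
- Metal-free SN2 opening of the remaining oxirane at C5 with PhCO2H and Bu4N(O2CPh) in toluene at 80 °C gives 8.

**Step 4.** The equilibrium may stop at a mixture, or the O5 benzoate may also migrate. The fallback runs from 7 back to 8 and replaces the migration by full deacylation and regioselective reacylation. NaOMe in MeOH gives the pentol F6. BzCl (2.05 equiv) with 2,4,6-collidine in CH2Cl2 at −40 °C then benzoylates the primary O7 and the least hindered secondary O5. O2 and O6 both flank the quaternary carbon and O1 is tertiary, so these react more slowly.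

## Further compounds
F1 | step 2 | racemic [(1S*,2S*,5S*,6S*)-1,2:5,6-diepoxycyclohexyl]methanol (racemate, relative configuration drawn) | OC[C@]12O[C@H]1CC[C@@H]3O[C@H]23
F2 | step 2 | [(1S,2S,5S,6S)-1,2:5,6-diepoxycyclohexyl]methyl (S)-2-methoxy-2-phenylacetate | CO[C@H](C(=O)OC[C@]12O[C@H]1CC[C@@H]3O[C@H]23)c1ccccc1
F3 | step 2 | [(1R,2R,5R,6R)-1,2:5,6-diepoxycyclohexyl]methyl (S)-2-methoxy-2-phenylacetate | CO[C@H](C(=O)OC[C@@]12O[C@@H]1CC[C@H]3O[C@@H]23)c1ccccc1
F4 | step 3 | (1S,2R,5S,6S)-5,6-epoxy-1-hydroxy-1-(hydroxymethyl)cyclohexan-2-yl benzoate | OC[C@]1(O)[C@H](OC(=O)c2ccccc2)CC[C@@H]2O[C@H]12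
F5 | step 3 | [(1S,2R,5S,6S)-5,6-epoxy-1,2-dihydroxycyclohexyl]methyl benzoate | O=C(OC[C@]1(O)[C@H](O)CC[C@@H]2O[C@H]12)c1ccccc1
F6 | step 4 | (1S,2R,5R,6S)-1-(hydroxymethyl)cyclohexane-1,2,5,6-tetrol | OC[C@]1(O)[C@H](O)CC[C@@H](O)[C@@H]1O
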